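**Retrosynthetic overview**
- Bisoflavolin G ⇐ removal of four O-benzyl groups ⇐ tetra-O-benzyl bis-isoflavone ⇐ closure of both pyranone rings (O1–C2 in each half) from a bis(1,2-diaryl-3,3-dimethoxypropanone).
- That bis-acetal ⇐ twofold oxidative 1,2-aryl shift (Cβ to Cα, creating both C3–C1' bonds) of an ether-linked bis(2'-hydroxychalcone).
- Bis-chalcone ⇐ two Claisen–Schmidt disconnections at the two C=C bonds: 4-(benzyloxy)benzaldehyde, a diaryl ether keto-aldehyde and 4,6-bis(benzyloxy)-3-chloro-2-hydroxyacetophenone. The diaryl ether ⇐ SNAr of 4-benzyloxy-2,3-dihydroxyacetophenone on 4-fluorobenzaldehyde.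
- Feature used: both halves are 3-aryl-4H-chromen-4-ones, and the ether oxygen on C8 of the 7-hydroxy half lies para to C1' of the 3-aryl ring of the 8-chloro half. Before the shift that ring carbon can carry a formyl group, which activates the ring for SNAr and later becomes C2 of the chloro half.
- Ring order: the hindered ether first, on simple benzenes; then the two C3 chains; then both aryl shifts together; last both pyranone rings (ring C of each half) in one acid step.

Key step: step 9

**Route**

Step 1
Reactants: 1 2,3,4-trihydroxyacetophenone (gallacetophenone)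
Product: 2 4-benzyloxy-2,3-dihydroxyacetophenone
Conditions: BnBr (1.05 equiv), NaHCO3, NaI (cat), DMF, 40 °C
Reagents that add atoms: benzyl bromide, BrCc1ccccc1
Why: Williamson etherification under a weak base should take only the 4-OH, the most acidic hydroxyl because it is para to the acetyl group, in line with the usual order of O-alkylation of gallacetophenone (4, then 3, then 2).

Step 2
Reactants: 2 4-benzyloxy-2,3-dihydroxyacetophenone; 3 4-fluorobenzaldehyde
Product: 4 4-[3-acetyl-6-(benzyloxy)-2-hydroxyphenoxy]benzaldehyde
Conditions: K2CO3 (2.5 equiv), DMF, 100 °C, N2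
Reagents that add atoms: none
Why: Nucleophilic aromatic substitution (addition–elimination through a Meisenheimer adduct) on the fluoroarene activated by the para formyl group should occur at the 3-OH, which is free of the hydrogen bond that ties the 2-OH to the acetyl carbonyl, and a Smiles-type aryl transfer between the neighbouring oxygens would favour the same ether because it keeps the acetyl-conjugated 2-phenoxide.

Step 3
Reactants: 4 4-[3-acetyl-6-(benzyloxy)-2-hydroxyphenoxy]benzaldehyde
Product: 5 1-{4-(benzyloxy)-3-[4-(1,3-dioxolan-2-yl)phenoxy]-2-hydroxyphenyl}ethanone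
Conditions: HOCH2CH2OH, p-TsOH·H2O (cat), toluene, reflux, Dean–Stark
Reagents that add atoms: ethylene glycol, OCCO
Why: Acid-catalysed acetalisation with azeotropic removal of water should be selective for the aldehyde, since the aryl ketone is conjugated, hindered and deactivated by the hydrogen-bonded ortho hydroxyl, and the mask keeps the acetyl group from condensing with the formyl group of a second molecule in the next step.

Step 4
Reactants: 5 1-{4-(benzyloxy)-3-[4-(1,3-dioxolan-2-yl)phenoxy]-2-hydroxyphenyl}ethanone; 6 4-(benzyloxy)benzaldehyde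
Product: 7 (E)-3-[4-(benzyloxy)phenyl]-1-{4-(benzyloxy)-3-[4-(1,3-dioxolan-2-yl)phenoxy]-2-hydroxyphenyl}prop-2-en-1-one
Conditions: KOH (50% aq), EtOH/THF, rt; then cold dilute AcOH to pH 6
Reagents that add atoms: none
Why: Claisen–Schmidt condensation, in which the methyl ketone enolate adds to the non-enolisable aldehyde and the aldol dehydrates by E1cB to the conjugated E enone, the thermodynamically favoured alkene, while the dioxolane and benzyl ethers are inert to hydroxide.

Step 5
Reactants: 7 (E)-3-[4-(benzyloxy)phenyl]-1-{4-(benzyloxy)-3-[4-(1,3-dioxolan-2-yl)phenoxy]-2-hydroxyphenyl}prop-2-en-1-one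
Product: 8 4-{6-(benzyloxy)-3-[(E)-3-(4-(benzyloxy)phenyl)prop-2-enoyl]-2-hydroxyphenoxy}benzaldehyde
Conditions: 2 M HCl, THF, rt
Reagents that add atoms: water, O
Why: Acid-catalysed hydrolysis of the aryl dioxolane is fast at room temperature, conditions under which the 2'-hydroxychalcone is not expected to close to the flavanone and the benzyl ethers are stable.

Step 6
Reactants: 9 2,4,6-trihydroxyacetophenone (phloroacetophenone)
Product: 10 4,6-bis(benzyloxy)-2-hydroxyacetophenone
Conditions: BnBr (2.1 equiv), K2CO3, DMF, rt
Reagents that add atoms: benzyl bromide, BrCc1ccccc1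
Why: Williamson etherification of the 4-OH and of one of the two equivalent ortho hydroxyls, after which the remaining hydroxyl is held in a hydrogen bond to the ketone and resists alkylation under carbonate conditions.

Step 7
Reactants: 10 4,6-bis(benzyloxy)-2-hydroxyacetophenone
Product: 11 4,6-bis(benzyloxy)-3-chloro-2-hydroxyacetophenone
Conditions: NCS (1.0 equiv), MeCN, 0 °C to rt
Reagents that add atoms: N-chlorosuccinimide, O=C1CCC(=O)N1Cl
Why: Electrophilic aromatic chlorination with one equivalent of N-chlorosuccinimide should enter at C3, ortho to the free hydrogen-bonded hydroxyl and para to the 6-benzyloxy group, as is usual for halogenation of 2-hydroxy-4,6-dialkoxyacetophenones, and the site should be confirmed by an HMBC correlation from the chelated OH before the material is carried on.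

Step 8
Reactants: 8 4-{6-(benzyloxy)-3-[(E)-3-(4-(benzyloxy)phenyl)prop-2-enoyl]-2-hydroxyphenoxy}benzaldehyde; 11 4,6-bis(benzyloxy)-3-chloro-2-hydroxyacetophenone
Product: 12 ether-linked bis-chalcone, (E)-1-[4-(benzyloxy)-3-(4-{(E)-3-[4,6-bis(benzyloxy)-3-chloro-2-hydroxyphenyl]-3-oxoprop-1-enyl}phenoxy)-2-hydroxyphenyl]-3-[4-(benzyloxy)phenyl]prop-2-en-1-one
Conditions: KOH (50% aq), EtOH/THF, rt; then cold dilute HCl
Reagents that add atoms: none
Why: Second Claisen–Schmidt condensation, in which 11 is the only enolisable ketone and the formyl group of 8 the only aldehyde, so the enolate of 11 should add there and dehydrate to the E enone, while the first enone and the benzyl ethers tolerate ethanolic hydroxide at room temperature.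

Step 9
Reactants: 12 ether-linked bis-chalcone
Product: 13 bis-acetal, 1-[4-(benzyloxy)-3-(4-{1-[4,6-bis(benzyloxy)-3-chloro-2-hydroxyphenyl]-3,3-dimethoxy-1-oxopropan-2-yl}phenoxy)-2-hydroxyphenyl]-2-[4-(benzyloxy)phenyl]-3,3-dimethoxypropan-1-one (mixture of diastereomers)
Conditions: Tl(NO3)3·3H2O (2.4 equiv), MeOH/HC(OMe)3/CH2Cl2, rt
Reagents that add atoms: methanol, CO
Why: Each enone should be attacked by trivalent thallium at the carbon alpha to the carbonyl while methanol adds at the benzylic carbon; the para-oxygenated aryl ring then bridges to the alpha carbon through a phenonium ion as monovalent thallium leaves, and methanol traps the resulting oxocarbenium ion as the dimethyl acetal. This is the known oxidative rearrangement of 2'-hydroxychalcones to 1,2-diaryl-3,3-dimethoxypropan-1-ones, here required at both enones of one molecule, so that the two C3–C1' bonds of the two future isoflavone units are made in one operation. No ring closes in this step; ring C of each half closes in step 10, each time by 6-exo-trig attack of the chelated phenol oxygen (future O1) on the oxocarbenium carbon (future C2) released from the acetal. The two new CH stereocentres arise without control, so 13 is a diastereomer mixture, and both become sp2 C3 atoms in step 10. The selectivity needed is aryl migration in preference to aurone formation and to oxidation of the phenolic rings; the benzyloxy group para on one migrating ring and the bridging aryloxy oxygen para on the other raise the migratory aptitude, and the chelated 2'-hydroxyls are poor nucleophiles toward the thallated enone.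

Step 10
Reactants: 13 bis-acetal
Product: 14 tetra-O-benzyl bis-isoflavone, 7-(benzyloxy)-3-[4-(benzyloxy)phenyl]-8-{4-[5,7-bis(benzyloxy)-8-chloro-4-oxo-4H-chromen-3-yl]phenoxy}-4H-chromen-4-one
Conditions: 10% HCl in MeOH/THF, 50 °C
Reagents that add atoms: none
Why: Acid ionises each dimethyl acetal to an oxocarbenium ion that is captured by the neighbouring chelated phenol oxygen (6-exo-trig, O1 to C2), and loss of the second methanol gives the aromatic pyranone; in the chloro half the only free hydroxyl is the one next to chlorine, so the chlorine ends at C8.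

Step 11
Reactants: 14 tetra-O-benzyl bis-isoflavone
Product: 15 Bisoflavolin G, 8-[4-(8-chloro-5,7-dihydroxy-4-oxo-4H-chromen-3-yl)phenoxy]-7-hydroxy-3-(4-hydroxyphenyl)-4H-chromen-4-one
Conditions: BCl3 (10 equiv), C6HMe5 (12 equiv), CH2Cl2, −78 to −40 °C; then MeOH, aqueous work-up
Reagents that add atoms: none
Why: Lewis-acid cleavage of the four aryl benzyl ethers by BCl3, with pentamethylbenzene trapping the benzyl cation by Friedel–Crafts alkylation, runs at low temperature without hydrogenolysis and so should leave the aryl chloride, the diaryl ether and the chromone double bonds untouched.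

**Compound list**
1 | 2,3,4-trihydroxyacetophenone (gallacetophenone) | CC(=O)c1ccc(O)c(O)c1O | starting material
2 | 4-benzyloxy-2,3-dihydroxyacetophenone | CC(=O)c1ccc(OCc2ccccc2)c(O)c1O | intermediate
3 | 4-fluorobenzaldehyde | O=Cc1ccc(F)cc1 | starting material
4 | 4-[3-acetyl-6-(benzyloxy)-2-hydroxyphenoxy]benzaldehyde | CC(=O)c1ccc(OCc2ccccc2)c(Oc2ccc(C=O)cc2)c1O | intermediate
5 | 1-{4-(benzyloxy)-3-[4-(1,3-dioxolan-2-yl)phenoxy]-2-hydroxyphenyl}ethanone | CC(=O)c1ccc(OCc2ccccc2)c(Oc2ccc(C3OCCO3)cc2)c1O | intermediate
6 | 4-(benzyloxy)benzaldehyde | O=Cc1ccc(OCc2ccccc2)cc1 | starting material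
7 | (E)-3-[4-(benzyloxy)phenyl]-1-{4-(benzyloxy)-3-[4-(1,3-dioxolan-2-yl)phenoxy]-2-hydroxyphenyl}prop-2-en-1-one | O=C(/C=C/c1ccc(OCc2ccccc2)cc1)c1ccc(OCc2ccccc2)c(Oc2ccc(C3OCCO3)cc2)c1O | intermediate
8 | 4-{6-(benzyloxy)-3-[(E)-3-(4-(benzyloxy)phenyl)prop-2-enoyl]-2-hydroxyphenoxy}benzaldehyde | O=Cc1ccc(Oc2c(OCc3ccccc3)ccc(C(=O)/C=C/c3ccc(OCc4ccccc4)cc3)c2O)cc1 | intermediate
9 | 2,4,6-trihydroxyacetophenone (phloroacetophenone) | CC(=O)c1c(O)cc(O)cc1O | starting material
10 | 4,6-bis(benzyloxy)-2-hydroxyacetophenone | CC(=O)c1c(OCc2ccccc2)cc(OCc2ccccc2)cc1O | intermediate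
11 | 4,6-bis(benzyloxy)-3-chloro-2-hydroxyacetophenone | CC(=O)c1c(OCc2ccccc2)cc(OCc2ccccc2)c(Cl)c1O | intermediate
12 | ether-linked bis-chalcone (both alkenes E) | O=C(/C=C/c1ccc(OCc2ccccc2)cc1)c1ccc(OCc2ccccc2)c(Oc2ccc(/C=C/C(=O)c3c(OCc4ccccc4)cc(OCc4ccccc4)c(Cl)c3O)cc2)c1O | intermediate
13 | bis(1,2-diaryl-3,3-dimethoxypropanone), mixture of diastereomers | COC(OC)C(c1ccc(OCc2ccccc2)cc1)C(=O)c1ccc(OCc2ccccc2)c(Oc2ccc(C(C(OC)OC)C(=O)c3c(OCc4ccccc4)cc(OCc4ccccc4)c(Cl)c3O)cc2)c1O | intermediate
14 | tetra-O-benzyl bis-isoflavone | O=c1c(-c2ccc(OCc3ccccc3)cc2)coc2c(Oc3ccc(-c4coc5c(Cl)c(OCc6ccccc6)cc(OCc6ccccc6)c5c4=O)cc3)c(OCc3ccccc3)ccc12 | intermediate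
15 | Bisoflavolin G | O=c1c(-c2ccc(O)cc2)coc2c(Oc3ccc(-c4coc5c(Cl)c(O)cc(O)c5c4=O)cc3)c(O)ccc12 | target

**Count**
Total steps: 11. Longest linear sequence: 9 (steps 1–5 and 8–11); the chloro ketone branch (steps 6 and 7) joins at step 8.

**Steps most likely to fail**

Step 9. The second migration may lag behind the first, because the bridging aryloxy ring is a weaker donor than the benzyloxyphenyl ring. At that enone, closure by the 2'-oxygen toward an aurone could then compete, and excess trivalent thallium could oxidise the phenolic rings. The fallback replaces the aryl shift by an acyl shift and sets out from 12. Both chelated hydroxyls would be capped (MOMCl, NaH, DMF, 0 °C) to give the bis(methoxymethyl) ether F1. Weitz–Scheffer epoxidation (H2O2, NaOH, MeOH/THF, 0 °C to rt) should then give the bis(trans-epoxide) F2. BF3·OEt2 in CH2Cl2 at 0 °C would open each epoxide at the benzylic carbon and trigger the 1,2-acyl shift of an α,β-epoxy ketone, giving the bis(2-aryl-3-oxopropanal) F3, which has the same carbon connectivity as the aryl-shift product. Warm HCl in MeOH would then remove the methoxymethyl groups and cyclodehydrate both halves, which returns to the route at 14.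

Step 2. Substitution at the phenoxide flanked on both sides may be slow, and at the temperature then needed base-mediated aldol condensation between acetyl and formyl groups, or arylation of the other oxygen, could take over. The fallback sets out from 2 and uses a copper-catalysed Ullmann-type O-arylation with commercial 2-(4-bromophenyl)-1,3-dioxolane (CuI, picolinic acid, K3PO4, DMSO, 90 °C, argon). The aldehyde is masked from the start, so no aldol pathway exists, and the product is 5 directly, where the route is rejoined with step 3 omitted. This fallback forms no compound outside the main list (F0).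

Step 8. The twice ortho-substituted ketone may enolise and condense slowly, so that during long exposure to hydroxide the existing enone could undergo retro-aldol exchange, conjugate addition or flavanone closure, and the aldehyde could disproportionate. The fallback forms the second enone under neutral conditions by a Wittig reaction and sets out from 11. Side-chain bromination with phenyltrimethylammonium tribromide in THF should give the α-bromo ketone F4. PPh3 in toluene would convert it into the phosphonium bromide F5, and aqueous Na2CO3 into the stabilised phosphorane F6. Heating F6 with aldehyde 8 in toluene should give the E enone and return to the route at 12.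

**Further compounds**
F1 | step 9 | bis(methoxymethyl) ether of bis-chalcone 12 | O=C(/C=C/c1ccc(OCc2ccccc2)cc1)c1ccc(OCc2ccccc2)c(Oc2ccc(/C=C/C(=O)c3c(OCc4ccccc4)cc(OCc4ccccc4)c(Cl)c3OCOC)cc2)c1OCOC
F2 | step 9 | bis(trans-epoxide) of F1 (one diastereomer drawn, expected as a mixture) | O=C([C@@H]1O[C@H]1c1ccc(OCc2ccccc2)cc1)c1ccc(OCc2ccccc2)c(Oc2ccc([C@@H]3O[C@H]3C(=O)c3c(OCc4ccccc4)cc(OCc4ccccc4)c(Cl)c3OCOC)cc2)c1OCOC
F3 | step 9 | bis(2-aryl-3-oxopropanal), methoxymethyl groups retained (mixture of diastereomers) | O=CC(c1ccc(OCc2ccccc2)cc1)C(=O)c1ccc(OCc2ccccc2)c(Oc2ccc(C(C=O)C(=O)c3c(OCc4ccccc4)cc(OCc4ccccc4)c(Cl)c3OCOC)cc2)c1OCOC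
F0 | step 2 | none | none
F4 | step 8 | 1-[4,6-bis(benzyloxy)-3-chloro-2-hydroxyphenyl]-2-bromoethanone | O=C(CBr)c1c(OCc2ccccc2)cc(OCc2ccccc2)c(Cl)c1O
F5 | step 8 | {2-[4,6-bis(benzyloxy)-3-chloro-2-hydroxyphenyl]-2-oxoethyl}triphenylphosphonium bromide | O=C(C[P+](c1ccccc1)(c1ccccc1)c1ccccc1)c1c(OCc2ccccc2)cc(OCc2ccccc2)c(Cl)c1O.[Br-]
F6 | step 8 | 1-[4,6-bis(benzyloxy)-3-chloro-2-hydroxyphenyl]-2-(triphenylphosphoranylidene)ethanone | O=C(C=P(c1ccccc1)(c1ccccc1)c1ccccc1)c1c(OCc2ccccc2)cc(OCc2ccccc2)c(Cl)c1O
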